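## The problem

Stypandrol (22) is two identical 2-acetyl-1,8-dihydroxy-3-methylnaphthalene halves joined by one aryl–aryl bond between C7 and C7', the carbons ortho to the C8 hydroxyl groups of the two rings B. There is no stereocentre, and the biaryl axis has only one hydroxyl group and one ring CH beside it on each side, so it should rotate freely; the whole task is regiochemical. Ring A is substituted at every position but C4 and carries oxygen, acetyl and methyl on three adjacent carbons (C1, C2, C3). Ring B carries only the C8 oxygen, which must end up peri to the C1 oxygen. The biaryl bond must form at C7 and not at C5, which is para to the C8 oxygen and just as activated. The free peri-dihydroxynaphthalene is easily oxidized toward quinones, and the acetyl group, wedged between two ortho substituents, is enolizable, hard to ketalize and incompatible with organolithium reagents unless masked; the phenols are therefore best released last. The key step is possible because ring B shares only the C4a–C8a bond with ring A and has its single heteroatom at C8, next to C8a, while C1 on the other side of C8a also bears oxygen. Ring A can thus act as an aryne across C4a–C8a, polarized by the C1 alkoxy group, and C5–C8 can come from an oxygenated diene that aromatizes by losing a small molecule.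

## Retrosynthesis

**22 from 21.** The four O–H bonds are cut first, leading back to the tetramethyl ether 21. Methyl ethers survive butyllithium, fluoride and hot copper and fall to BBr3 in one operation, so the oxidation-prone tetrol appears only in the last flask. The forward step must cleave four aryl methyl ethers without touching two aryl ketones.

**21 from 20.** The C7–C7' bond is cut symmetrically to two molecules of iodide 20. A phenolic oxidative dimerization at the diol stage would be one step shorter, but a 1-naphthol with a free para position (C5) couples ortho and para with little preference and over-oxidizes easily. A halide at C7 removes that ambiguity. The precursor is half the size, and the forward step is a reductive homocoupling of an aryl iodide with one ortho substituent.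

**20 from 16.** The C7–I bond is cut to give naphthalene 16. Electrophilic halogenation of a 1,8-dimethoxynaphthalene goes para (C5 or C4), so the iodine is placed by methoxy-directed lithiation instead: C7 is the only carbon ortho to a methoxy group that still bears hydrogen. The forward step needs the methyl ketone hidden from butyllithium; it is converted in the flask into its enol silyl ether 17, lithiated to 18, iodinated to 19 and unmasked on work-up.

**16 from 11 and 13 (key disconnection).** The C8a–C8 and C4a–C5 bonds are cut, so that ring B falls away as a four-carbon diene and ring A becomes aryne 14, generated from silyl triflate 11. The diene is 3-methoxy-2-pyrone 13; the bridged lactone 15 loses CO2 and gives ring B aromatic at once. Compared with a cut through ring A, or with a stepwise annulation of ring B from a benzylic anion, this cut keeps the crowded ring A intact from a commercial benzene and forms ring B at the final oxidation level. The precursors are one benzene and one pyrone. The forward reaction must put the pyrone's methoxy carbon on C8a rather than C4a.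

**11 from 9, 9 from 5.** The aryl triflate of 11 is traced to the isopropyl carbamate 9, which is cleaved by mild base to phenol 10 and triflated in the same flask. The C–Si bond of 9 is cut back to carbamate 5, since the carbon between the carbamate oxygen and the methoxy group is the one site activated by both directing groups. This is preferred over halogenation followed by silyl migration from oxygen to carbon: electrophilic halogenation of this ring favours the position para to the methoxy group, whereas the cooperative lithiation is unambiguous. The ketone is again masked in the flask, as the enol silyl ether in 6, 7 and 8.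

**5 from 4, 3, 2 and 1.** The carbamate C–O bond is cut to phenol 4, and the two oxygens of 4 are traced to commercial orcacetophenone 1. The hydrogen bond between the C2 hydroxyl and the acetyl group differentiates the two hydroxyls: the free para hydroxyl is benzylated first (2), the chelated one is then methylated (3), and hydrogenolysis frees the para hydroxyl (4). Direct carbamoylation of 1 followed by methylation would be shorter, but the base needed to methylate the chelated phenol endangers an N–H aryl carbamate.

**13 from 12.** The O–CH3 bond of the diene is cut to commercial 3-hydroxy-2-pyrone 12. The hydroxyl must be capped because a free enol would add to the aryne through oxygen.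

## Roads not taken

**Alternative 1:** The cut runs through ring A (C1–C2, C3–C4 and C4a–C8a), so ring A is assembled from three alkynes and ring B is the saturated tether of a diyne. In the forward direction the ynol ether ynone diyne A2 and the unsymmetrical ynone A3 would undergo a metal-catalysed (2+2+2) cycloaddition (RhCl(PPh3)3 or CpCo(CO)2) to give tetralone A1, closing both rings in one step.
- Merits: every substituent of ring A is fixed by the choice of alkyne, no organolithium reagent meets the ketone, and the C8 oxygen is already present as the tetralone carbonyl.
- Weak points: A3 can insert in two orientations and only one places the acetyl group next to the ethoxy carbon; the push–pull alkyne A2 is labile to water and to conjugate addition; homo-oligomerization competes with the cross reaction; and ring B of A1 is at the wrong oxidation level, so dehydrogenation, ether cleavage and C7 functionalization still follow.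
- Comparison: in atom economy and in steps to the bicyclic skeleton this road is at least as good. The chosen plan sets against it a regiochemical bias that rests on the known distortion of 3-alkoxyarynes rather than on catalyst tuning, and a ring B that is aromatic as formed.

**Alternative 2:** The cut removes C5–C6 and C7–C8 in both halves at once and keeps the C7–C7' bond, which is already present in the diene diester A6. Two equivalents of the laterally lithiated symmetrical isophthalate A5 would add to the two methylene termini of A6, and each ester enolate would close onto the neighbouring aryl ester to give bitetralone A4.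
- Merits: the biaryl linkage is fixed by construction, the symmetry of the target is used fully, and A5 needs no differentiation of its esters or methyl groups.
- Weak points: after the first conjugate addition the acceptor is a delocalized dienolate and no longer electrophilic at its second terminus; the two ring closures create adjacent quaternary centres at C7 and C7'; and A4 is far from 22, needing double dealkoxycarbonylation, dehydrogenation of both rings B, conversion of two di-ortho-substituted aryl esters into acetyl groups, and demethylation.
- Comparison: on the regiochemistry of dimerization this road is better, since the chosen plan needs a directed iodination and a homocoupling. The chosen plan sets against it an acetyl group carried from the first compound, an aromatic ring B, and steps that each have close precedent.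

**Alternative 3:** The cut is the C5–C6 bond: ring B is closed from the C4a methyl group and a three-carbon enaminone chain on C8a. The symmetrical diketone A9 would be converted to the mono-enaminone A8; a strong base would deprotonate the C4a methyl group to an ortho-quinodimethane enolate that closes C5–C6 by 6π-electrocyclization and expels dimethylamine, giving naphthol A7.
- Merits: very short, no transition metal and no aryne; A7 has the C8 hydroxyl free and the C1 oxygen methylated, a differentiation the chosen route does not deliver.
- Weak points: A9 has two equivalent acetyl groups, so the mono-enaminone forms alongside the bis-enaminone; in A8 the remaining acetyl methyl group is far more acidic than the lateral methyl group and consumes base first; the C3 methyl group is activated in the same vinylogous way; and ring closure needs the hindered enaminone to become coplanar with the ring.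
- Comparison: in step count to the naphthalene and in differentiation of the two oxygens this road is better. The chosen plan sets against it the absence of a statistical step and of competing acidic sites. The missing differentiation costs it little, because the C8 methoxy group alone directs lithiation to C7.

Key step: step 8

## Route

Assumption: the C7–C7' axis of 22 is configurationally labile at room temperature (one ortho hydroxyl on each side), so the target is treated as a single achiral compound.

Step 1
Reactants: 1 1-(2,4-dihydroxy-6-methylphenyl)ethan-1-one (orcacetophenone)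
Product: 2 1-[4-(benzyloxy)-2-hydroxy-6-methylphenyl]ethan-1-one
Conditions: BnBr (1.05 equiv), K2CO3, acetone, reflux
Reagents that add atoms: benzyl bromide, BrCc1ccccc1
Why: Williamson etherification; the C2 hydroxyl is tied up in a hydrogen bond to the acetyl oxygen and is much less nucleophilic, so one equivalent of halide should react at the para hydroxyl only.

Step 2
Reactants: 2 1-[4-(benzyloxy)-2-hydroxy-6-methylphenyl]ethan-1-one
Product: 3 1-[4-(benzyloxy)-2-methoxy-6-methylphenyl]ethan-1-one
Conditions: MeI (excess), K2CO3, DMF, 50 °C
Reagents that add atoms: iodomethane, CI
Why: Williamson etherification of the chelated phenol under more forcing conditions; carbonate is too weak a base to enolize and C-methylate the ketone.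

Step 3
Reactants: 3 1-[4-(benzyloxy)-2-methoxy-6-methylphenyl]ethan-1-one
Product: 4 1-(4-hydroxy-2-methoxy-6-methylphenyl)ethan-1-one
Conditions: H2 (1 atm), Pd/C, EtOAc, rt
Reagents that add atoms: none
Why: Hydrogenolysis of a benzyl aryl ether; the acetyl group, twisted out of the ring plane by its two ortho neighbours, should be reduced much more slowly than the benzyl ether is cleaved.

Step 4
Reactants: 4 1-(4-hydroxy-2-methoxy-6-methylphenyl)ethan-1-one
Product: 5 4-acetyl-3-methoxy-5-methylphenyl N-(propan-2-yl)carbamate
Conditions: i-PrNCO, Et3N (cat.), CH2Cl2, rt
Reagents that add atoms: 2-isocyanatopropane (isopropyl isocyanate), CC(C)N=C=O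
Why: Amine-catalysed addition of a phenol to an isocyanate; it installs a strong ortho-directing group that can later be removed with mild base.

Step 5
Reactants: 5 4-acetyl-3-methoxy-5-methylphenyl N-(propan-2-yl)carbamate
Product: 9 4-acetyl-3-methoxy-5-methyl-2-(trimethylsilyl)phenyl N-(propan-2-yl)carbamate, via bis-silylated enol ether carbamate 6 (not isolated), via aryllithium 7 (not isolated), via C-silylated enol ether carbamate 8 (not isolated)
Conditions: TBSOTf (2.3 equiv), TMEDA, Et2O, 0 °C to rt; n-BuLi (3.5 equiv), TMEDA, −78 °C; TMSCl, −78 °C to rt; 1 M aq. HCl, THF, 0 °C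
Reagents that add atoms: chlorotrimethylsilane, C[Si](C)(C)Cl; tert-butyldimethylsilyl trifluoromethanesulfonate, CC(C)(C)[Si](C)(C)OS(=O)(=O)C(F)(F)F (its silyl groups are present only in 6 to 8)
Why: Directed ortho-metalation; the N-silylated carbamate and the methoxy group together direct lithium to the one carbon between them, and the same silyl triflate turns the hindered methyl ketone into an enol silyl ether that is inert to butyllithium at −78 °C and is hydrolysed with the N-silyl group on acidic work-up.

Step 6
Reactants: 9 4-acetyl-3-methoxy-5-methyl-2-(trimethylsilyl)phenyl N-(propan-2-yl)carbamate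
Product: 11 4-acetyl-3-methoxy-5-methyl-2-(trimethylsilyl)phenyl trifluoromethanesulfonate, via silylated phenol 10 (not isolated)
Conditions: DBU, Et2NH, MeCN, 40 °C; PhNTf2, rt
Reagents that add atoms: N-phenylbis(trifluoromethanesulfonimide), O=S(=O)(N(c1ccccc1)S(=O)(=O)C(F)(F)F)C(F)(F)F
Why: E1cB cleavage of the N–H carbamate (the isocyanate is scavenged by diethylamine) followed by triflation of the phenoxide in the same flask; no acid or fluoride is present, so the aryl–silicon bond and the ketone remain.

Step 7
Reactants: 12 3-hydroxy-2H-pyran-2-one
Product: 13 3-methoxy-2H-pyran-2-one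
Conditions: MeI, K2CO3, acetone, reflux
Reagents that add atoms: iodomethane, CI
Why: O-Alkylation of an acidic enol; anhydrous carbonate in acetone should leave the lactone ring closed.

Step 8
Reactants: 11 4-acetyl-3-methoxy-5-methyl-2-(trimethylsilyl)phenyl trifluoromethanesulfonate; 13 3-methoxy-2H-pyran-2-one
Product: 16 1-(1,8-dimethoxy-3-methylnaphthalen-2-yl)ethan-1-one, via aryne 14 (not isolated), via bridged lactone 15 (not isolated)
Conditions: CsF (3 equiv), 13 (3 equiv), MeCN, rt to 60 °C
Reagents that add atoms: none
Why: Fluoride attacks the trimethylsilyl group of 11 and triflate leaves from the neighbouring carbon, giving aryne 14 with its strained bond between the future C4a and C8a. Pyrone 13 adds as a diene through C3 and C6 in a concerted, asynchronous (4+2) cycloaddition; the closest known reaction type is the Diels–Alder reaction of arynes with 2-pyrones followed by decarboxylation to naphthalenes. The electron-withdrawing C1 methoxy group distorts the aryne so that C4a is the flatter, more electrophilic terminus, and the unsubstituted C6 of the pyrone, made electron-rich by the 3-methoxy group, bonds there first; C3 then closes onto C8a, placing the pyrone oxygen at C8, peri to C1. Ring B is thus closed by intermolecular annulation, the two new bonds C8a–C8 and C4a–C5 completing a six-membered carbocycle on the aryne edge. Bridged lactone 15 then loses CO2 in a retro-(4+2) step driven by aromatization. The two bridgehead stereocentres of 15 form as a racemate and vanish with the CO2, so no stereocontrol is needed. The selectivity that matters is regiochemistry, and the methoxy groups on aryne and diene act in the same sense; excess 13 intercepts the short-lived aryne, and the twisted acetyl group should be a spectator under CsF.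

Step 9
Reactants: 16 1-(1,8-dimethoxy-3-methylnaphthalen-2-yl)ethan-1-one
Product: 20 1-(7-iodo-1,8-dimethoxy-3-methylnaphthalen-2-yl)ethan-1-one, via enol silyl ether 17 (not isolated), via aryllithium 18 (not isolated), via iodinated enol silyl ether 19 (not isolated)
Conditions: TBSOTf (1.2 equiv), TMEDA, Et2O, 0 °C to rt; n-BuLi (2.4 equiv), TMEDA, 0 °C; ICH2CH2I, −78 °C to rt; 1 M aq. HCl, THF, rt
Reagents that add atoms: 1,2-diiodoethane, ICCI; tert-butyldimethylsilyl trifluoromethanesulfonate, CC(C)(C)[Si](C)(C)OS(=O)(=O)C(F)(F)F (its silyl group is present only in 17 to 19)
Why: Methoxy-directed ortho-lithiation; C7 is the only carbon ortho to a methoxy group that still bears hydrogen, the ketone is masked in the flask as in step 5, and 1,2-diiodoethane iodinates the aryllithium without attacking the enol ether.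

Step 10
Reactants: 20 1-(7-iodo-1,8-dimethoxy-3-methylnaphthalen-2-yl)ethan-1-one (two molecules)
Product: 21 1,1'-(1,1',8,8'-tetramethoxy-6,6'-dimethyl-[2,2'-binaphthalene]-7,7'-diyl)di(ethan-1-one)
Conditions: Cu powder (activated), DMF, 150 °C
Reagents that add atoms: none
Why: Classical Ullmann homocoupling of an ortho-alkoxy aryl iodide on copper metal; the iodide fixes the site of the new C7–C7' bond, and the ketone and ethers should be inert to copper at this temperature.

Step 11
Reactants: 21 1,1'-(1,1',8,8'-tetramethoxy-6,6'-dimethyl-[2,2'-binaphthalene]-7,7'-diyl)di(ethan-1-one)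
Product: 22 1,1'-(1,1',8,8'-tetrahydroxy-6,6'-dimethyl-[2,2'-binaphthalene]-7,7'-diyl)di(ethan-1-one) (stypandrol)
Conditions: BBr3 (excess), CH2Cl2, −78 °C to rt; H2O
Reagents that add atoms: none
Why: Lewis acid cleavage of aryl methyl ethers; the ethers next to the acetyl groups are activated by chelation and the peri ethers follow, the ketones are untouched, and the oxidation-prone tetrol is formed only in this last step.

## Compound list

1 | 1-(2,4-dihydroxy-6-methylphenyl)ethan-1-one (orcacetophenone) | CC(=O)c1c(C)cc(O)cc1O | starting material
2 | 1-[4-(benzyloxy)-2-hydroxy-6-methylphenyl]ethan-1-one | CC(=O)c1c(C)cc(OCc2ccccc2)cc1O | intermediate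
3 | 1-[4-(benzyloxy)-2-methoxy-6-methylphenyl]ethan-1-one | CC(=O)c1c(C)cc(OCc2ccccc2)cc1OC | intermediate
4 | 1-(4-hydroxy-2-methoxy-6-methylphenyl)ethan-1-one | CC(=O)c1c(C)cc(O)cc1OC | intermediate
5 | 4-acetyl-3-methoxy-5-methylphenyl N-(propan-2-yl)carbamate | CC(=O)c1c(C)cc(OC(=O)NC(C)C)cc1OC | intermediate
6 | 4-{1-[(tert-butyldimethylsilyl)oxy]ethenyl}-3-methoxy-5-methylphenyl N-(tert-butyldimethylsilyl)-N-(propan-2-yl)carbamate (not isolated) | C=C(O[Si](C)(C)C(C)(C)C)c1c(C)cc(OC(=O)N(C(C)C)[Si](C)(C)C(C)(C)C)cc1OC | intermediate
7 | 2-lithio derivative of 6, lithium on the carbon between the carbamate oxygen and the methoxy group (not isolated) | COc1c([Li])c(OC(=O)N(C(C)C)[Si](C)(C)C(C)(C)C)cc(C)c1C(=C)O[Si](C)(C)C(C)(C)C | intermediate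
8 | 4-{1-[(tert-butyldimethylsilyl)oxy]ethenyl}-3-methoxy-5-methyl-2-(trimethylsilyl)phenyl N-(tert-butyldimethylsilyl)-N-(propan-2-yl)carbamate (not isolated) | COc1c([Si](C)(C)C)c(OC(=O)N(C(C)C)[Si](C)(C)C(C)(C)C)cc(C)c1C(=C)O[Si](C)(C)C(C)(C)C | intermediate
9 | 4-acetyl-3-methoxy-5-methyl-2-(trimethylsilyl)phenyl N-(propan-2-yl)carbamate | CC(=O)c1c(C)cc(OC(=O)NC(C)C)c([Si](C)(C)C)c1OC | intermediate
10 | 1-[4-hydroxy-2-methoxy-6-methyl-3-(trimethylsilyl)phenyl]ethan-1-one (not isolated) | CC(=O)c1c(C)cc(O)c([Si](C)(C)C)c1OC | intermediate
11 | 4-acetyl-3-methoxy-5-methyl-2-(trimethylsilyl)phenyl trifluoromethanesulfonate | CC(=O)c1c(C)cc(OS(=O)(=O)C(F)(F)F)c([Si](C)(C)C)c1OC | intermediate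
12 | 3-hydroxy-2H-pyran-2-one | Oc1cccoc1=O | starting material
13 | 3-methoxy-2H-pyran-2-one | COc1cccoc1=O | intermediate
14 | 1-(2-methoxy-6-methyl-3,4-didehydrophenyl)ethan-1-one (aryne, not isolated) | CC(=O)C1=C(OC)C#CC=C1C | intermediate
15 | 6-acetyl-4,5-dimethoxy-7-methyl-1,4-dihydro-1,4-(epoxymethano)naphthalen-10-one, benzo-fused 2-oxabicyclo[2.2.2]octadienone (racemic, one enantiomer written, not isolated) | COc1c(C(C)=O)c(C)cc2c1[C@@]1(OC)C=C[C@@H]2OC1=O | intermediate
16 | 1-(1,8-dimethoxy-3-methylnaphthalen-2-yl)ethan-1-one | CC(=O)c1c(C)cc2cccc(OC)c2c1OC | intermediate
17 | tert-butyl{[1-(1,8-dimethoxy-3-methylnaphthalen-2-yl)ethenyl]oxy}dimethylsilane (not isolated) | C=C(O[Si](C)(C)C(C)(C)C)c1c(C)cc2cccc(OC)c2c1OC | intermediate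
18 | 7-lithio derivative of 17 (not isolated) | C=C(O[Si](C)(C)C(C)(C)C)c1c(C)cc2ccc([Li])c(OC)c2c1OC | intermediate
19 | tert-butyl{[1-(7-iodo-1,8-dimethoxy-3-methylnaphthalen-2-yl)ethenyl]oxy}dimethylsilane (not isolated) | C=C(O[Si](C)(C)C(C)(C)C)c1c(C)cc2ccc(I)c(OC)c2c1OC | intermediate
20 | 1-(7-iodo-1,8-dimethoxy-3-methylnaphthalen-2-yl)ethan-1-one | CC(=O)c1c(C)cc2ccc(I)c(OC)c2c1OC | intermediate
21 | 1,1'-(1,1',8,8'-tetramethoxy-6,6'-dimethyl-[2,2'-binaphthalene]-7,7'-diyl)di(ethan-1-one) | CC(=O)c1c(C)cc2ccc(-c3ccc4cc(C)c(C(C)=O)c(OC)c4c3OC)c(OC)c2c1OC | intermediate
22 | 1,1'-(1,1',8,8'-tetrahydroxy-6,6'-dimethyl-[2,2'-binaphthalene]-7,7'-diyl)di(ethan-1-one) (stypandrol) | CC(=O)c1c(C)cc2ccc(-c3ccc4cc(C)c(C(C)=O)c(O)c4c3O)c(O)c2c1O | target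

## Step count and least certain steps

Total step count: 11. Longest linear sequence: 10 steps (steps 1 to 6 and 8 to 11); step 7 is a one-step side branch.

**Step 8 (key step).** The most likely failure is poor regiocontrol, with the methoxy-bearing pyrone terminus bonding to C4a and the ring B oxygen ending up at C5. The second is loss of the short-lived aryne to fluoride, to its own precursor or to the ketone, because the electron-poor pyrone is a sluggish diene. Fallback, from 11 back to 16: the aryne is generated with CsF in the presence of 1-methoxycyclohexa-1,3-diene, a more electron-rich and more strongly polarized diene. This should give the bicyclic adduct 1-(1,8-dimethoxy-6-methyl-1,4-dihydro-1,4-ethanonaphthalen-7-yl)ethan-1-one F1, which is heated to about 200 °C in o-dichlorobenzene to expel ethene in a retro-Diels–Alder (Alder–Rickert) step, returning to the route at 16.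

**Step 5.** What may go wrong is incomplete masking of the ketone before butyllithium is added, so that the base adds to or enolizes the carbonyl; lithiation on the other side of the carbamate; migration of the carbamoyl group to carbon on warming; or loss of the new aryl–silicon bond by protonation during acidic unmasking. Fallback, from 5 back to 9, with the carbonyl carried one oxidation level lower:
- NaBH4 in MeOH reduces 5 to the carbinol 4-(1-hydroxyethyl)-3-methoxy-5-methylphenyl N-(propan-2-yl)carbamate F2.
- The same silylation, lithiation and C-silylation sequence, with mild aqueous work-up, gives 4-{1-[(tert-butyldimethylsilyl)oxy]ethyl}-3-methoxy-5-methyl-2-(trimethylsilyl)phenyl N-(propan-2-yl)carbamate F3, in which the alcohol is a robust silyl ether.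
- HF·pyridine in THF frees the alcohol to give 4-(1-hydroxyethyl)-3-methoxy-5-methyl-2-(trimethylsilyl)phenyl N-(propan-2-yl)carbamate F4.
- Dess–Martin periodinane oxidizes F4 to 9.

**Step 9.** What may go wrong is competing deprotonation of the C3 methyl group, or attack of butyllithium at silicon of the enol ether, releasing an enolate that consumes the iodine source and leaves the lithiation incomplete. Fallback, from 16 directly to 22, bypassing 20 and 21: BBr3 in CH2Cl2 demethylates 16 to 1-(1,8-dihydroxy-3-methylnaphthalen-2-yl)ethan-1-one F5, which is dimerized by phenolic oxidative coupling with FeCl3 adsorbed on SiO2 under argon (trivalent iron as an inner-sphere one-electron oxidant). This is shorter but has to contend with coupling at C5 and with over-oxidation, which is why it is held in reserve.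

**Step 10.** What may go wrong is reductive loss of iodine in place of coupling at the high temperature, or slow conversion on the copper surface. Fallback, from 20 back to 21: half of the iodide is converted with B2pin2, Pd(dppf)Cl2 and KOAc in dioxane into the boronate 1-[1,8-dimethoxy-3-methyl-7-(4,4,5,5-tetramethyl-1,3,2-dioxaborolan-2-yl)naphthalen-2-yl]ethan-1-one F6, which is cross-coupled with the other half of 20 under Suzuki–Miyaura conditions (Pd(PPh3)4, K3PO4, dioxane/H2O) to give 21.

## Further compounds

F1 | step 8 | 1-(1,8-dimethoxy-6-methyl-1,4-dihydro-1,4-ethanonaphthalen-7-yl)ethan-1-one (racemic, one enantiomer written) | COc1c(C(C)=O)c(C)cc2c1[C@@]1(OC)C=C[C@@H]2CC1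
F2 | step 5 | 4-(1-hydroxyethyl)-3-methoxy-5-methylphenyl N-(propan-2-yl)carbamate (racemic) | CC(O)c1c(C)cc(OC(=O)NC(C)C)cc1OC
F3 | step 5 | 4-{1-[(tert-butyldimethylsilyl)oxy]ethyl}-3-methoxy-5-methyl-2-(trimethylsilyl)phenyl N-(propan-2-yl)carbamate (racemic) | CC(O[Si](C)(C)C(C)(C)C)c1c(C)cc(OC(=O)NC(C)C)c([Si](C)(C)C)c1OC
F4 | step 5 | 4-(1-hydroxyethyl)-3-methoxy-5-methyl-2-(trimethylsilyl)phenyl N-(propan-2-yl)carbamate (racemic) | CC(O)c1c(C)cc(OC(=O)NC(C)C)c([Si](C)(C)C)c1OC
F5 | step 9 | 1-(1,8-dihydroxy-3-methylnaphthalen-2-yl)ethan-1-one | CC(=O)c1c(C)cc2cccc(O)c2c1O
F6 | step 10 | 1-[1,8-dimethoxy-3-methyl-7-(4,4,5,5-tetramethyl-1,3,2-dioxaborolan-2-yl)naphthalen-2-yl]ethan-1-one | CC(=O)c1c(C)cc2ccc(B3OC(C)(C)C(C)(C)O3)c(OC)c2c1OC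
A1 | alternative 1 | 7-acetyl-8-ethoxy-6-methyl-3,4-dihydronaphthalen-1(2H)-one | CCOc1c(C(C)=O)c(C)cc2c1C(=O)CCC2
A2 | alternative 1 | 1-ethoxyocta-1,7-diyn-3-one | CCOC#CC(=O)CCCC#C
A3 | alternative 1 | pent-3-yn-2-one | CC#CC(C)=O
A4 | alternative 2 | tetramethyl 8,8'-dimethoxy-6,6'-dimethyl-1,1'-dioxo-3,3',4,4'-tetrahydro-[2,2'-binaphthalene]-2,2',7,7'-tetracarboxylate (mixture of diastereomers) | COC(=O)c1c(C)cc2c(c1OC)C(=O)C(C(=O)OC)(CC2)C1(C(=O)OC)CCc2cc(C)c(C(=O)OC)c(OC)c2C1=O
A5 | alternative 2 | dimethyl 2-methoxy-4,6-dimethylbenzene-1,3-dicarboxylate | COC(=O)c1c(C)cc(C)c(C(=O)OC)c1OC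
A6 | alternative 2 | dimethyl 2,3-dimethylidenebutanedioate | C=C(C(=O)OC)C(=C)C(=O)OC
A7 | alternative 3 | 1-(8-hydroxy-1-methoxy-3-methylnaphthalen-2-yl)ethan-1-one | CC(=O)c1c(C)cc2cccc(O)c2c1OC
A8 | alternative 3 | (E)-1-(3-acetyl-2-methoxy-4,6-dimethylphenyl)-3-(dimethylamino)prop-2-en-1-one | CC(=O)c1c(C)cc(C)c(C(=O)/C=C/N(C)C)c1OC
A9 | alternative 3 | 1,1'-(2-methoxy-4,6-dimethyl-1,3-phenylene)di(ethan-1-one) | CC(=O)c1c(C)cc(C)c(C(C)=O)c1OC
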